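If chain ends that turn G into Q die while G is still present, the flask stops short of full conversion, and you need to know how far it gets.

the same everywhere: J 2.6 mM; L 3.1 mM

| charge | G | X | remark | time |
|---|---|---|---|---|
| ochre | 0.51 M | 0.0228 M | run made earlier |  |
| epsilon | 0.76 M | 0.00800 M |  | 40 min |
| alpha | 0.76 M | 0.0228 M |  | 40 min |
| eta | 0.76 M | 0.100 M |  | 40 min |
| delta | 0.76 M | 0.0600 M |  | 40 min |

ochre run (percent of the G charged): time / min: Q / % = 2.50: 47; 5.00: 66; 8.00: 76; 10.0: 80; 12.0: 83; 15.0: 84

(standard deviation of a reading: 2 percentage points)

- the numbers in the tables scatter by 2 percentage points (one standard deviation)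
- no earlier run changes the charge of X; that part of a forecast is a guess

- ranking by amount of Q, in percent of the G charged, from high to low, at 40 min (epsilon / alpha / eta / delta)
- the amount of Q, in percent of the G charged of the flask you put first, at 40 min
- the amount of Q, in percent of the G charged of the flask you put last, at 40 min

**Main step.** Suppose ends started by J turn G into Q at a rate proportional to G. Measure each flask by its reach, the natural log of the G charged over the G left. With a fixed number of ends, reach grows in step with time and the charge of G drops out. The first ochre reading gives 0.254 min⁻¹. That rate leaves 2.21% of the G at 15.0 min, but ochre shows 16.0%.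

**Dying ends.** Now let the ends decay with a first-order constant d. Each equal stretch of time then adds exp(−d·t) times the reach of the stretch before. Ochre reads 1.08 at 5.00 min and 1.61 at 10.0 min, which gives d = 0.142 min⁻¹. Summing the stretches gives the ceiling reach, the reach at which the ends are gone: 2.12, a reading that carries the scatter.

**Adding X.** My guess, untested by any run, is that X kills the ends. Every asked flask holds more X than J or L, even in epsilon, but that does not by itself keep X constant. As a further assumption I hold X at its charge, which makes the loss pseudo-first-order, with d proportional to X and the ceiling inversely proportional to X; I trust this least in epsilon, the flask with the smallest charge of X. I leave the ceiling unchanged by the charge of G. Eta then reaches 38.4% Q, delta 55.4% and alpha 88.0%. Going round once more with the scaled d, epsilon has covered 86.4% of its ceiling by 40 min, which gives 99.5% Q. My order is epsilon, alpha, delta, eta.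

The forecast differs: it gives eta > delta > alpha > epsilon, from 91% down to 88%, while noting that “X could instead retard the reaction”.

The flasks give epsilon > alpha > delta > eta: 99.8%, 92.7%, 62.3% and 44.2%.

    G + E → Q + E, rate k1*[E]*[G] (k = 2.90 M⁻¹ s⁻¹)
    G + J → E + Q (k = 0.239 M⁻¹ s⁻¹)
    J + L → Z (k = 24.8 M⁻¹ s⁻¹)
    E + X → D (k = 0.0953 M⁻¹ s⁻¹)

**Ends against G.** In eta, growth gives G a half-life of 3.7 min at 1.06 min, longer than the 1.24 min of eta's slowest mode at 40.0 min. Eta has 92% of its growth up to the asked time behind it at 4.00 min, and 55.8% of its G stands unused at 40.0 min. The ceiling 2.12, scaled by X, gives eta 38.4% Q against the 44.2% found, and for a neighbour of eta charged with 0.17 M of X it gives 24.8%, where that flask holds 29.0%.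

(The readings stem from a simulated flask on assumed constants; scatter was added.)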